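**Retrosynthetic overview**
- The target is unmasked last from its penta-O-methyl form (four aryl methyl ethers and the methyl ester) with BBr3.
- Ring B (the pyranone) closes last: C2–C3 by Claisen condensation of a 2-hydroxy-6-heptyl-4-methoxyacetophenone (ring A, from 5-heptylresorcinol) with the ring C arylacetate, then O1–C2 by cyclodehydration.
- The arylacetate comes from a 2-(benzyloxy)ethyl side chain on ring C by debenzylation and oxidation.
- The strategy rests on ring C: the carboxyl-bearing C1' sits between the CH2-bearing C2' and the oxygenated C6', with further oxygens at C3' and C4'. Ring C is therefore made first as a cyclohexane-1,3-dione, by forming C1'–C2' (Michael) and C5'–C6' (Claisen) from dimethyl malonate and an α-methoxy enone, and is then dehydrogenated to the benzene ring.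
- The enone comes from Horner–Wadsworth–Emmons olefination of 3-(benzyloxy)propanal. Ring order: ring C, then ring B onto the purchased ring A.

Key step: step 3

Assumption: the target has no stereocentres, so neither the sp3 centres created in the annulation nor the enone geometry need control; the α-methoxy enone is written as its expected major (Z) isomer, and any (E) isomer is carried along because both give the same adduct.

**Step 1**
Reactants: 1 dimethyl (1-diazo-2-oxopropyl)phosphonate
Product: 2 dimethyl (1-methoxy-2-oxopropyl)phosphonate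
Conditions: Rh2(OAc)4 (1 mol%), MeOH (5 equiv), toluene, 80 °C
Reagents that add atoms: methanol, CO
Why: Rhodium carbenoid O–H insertion, in which the acceptor carbenoid formed from the diazo ketophosphonate is trapped by methanol faster than it can rearrange, a known way to α-alkoxy phosphonates.

**Step 2**
Reactants: 2 dimethyl (1-methoxy-2-oxopropyl)phosphonate; 3 3-(benzyloxy)propanal
Product: 4 (Z)-6-(benzyloxy)-3-methoxyhex-3-en-2-one
Conditions: NaH (1.05 equiv), THF, 0 °C; then 3, 0 °C to rt
Reagents that add atoms: none
Why: Horner–Wadsworth–Emmons olefination of an unhindered aldehyde by the preformed, weakly basic ketophosphonate anion, which spares the β-benzyloxy aldehyde from elimination and should favour the (Z) enol ether with the acetyl group trans to the chain.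

**Step 3**
Reactants: 4 (Z)-6-(benzyloxy)-3-methoxyhex-3-en-2-one; 5 dimethyl malonate
Product: 7 methyl 6-[2-(benzyloxy)ethyl]-5-methoxy-2,4-dioxocyclohexane-1-carboxylate (diastereomer and keto-enol mixture), via malonate Michael adduct 6 (not isolated)
Conditions: 5 (1.2 equiv), NaOMe (1.2 equiv), MeOH, rt then reflux; cold 1 M HCl work-up
Reagents that add atoms: none
Why: NaOMe converts 5 into sodiomalonate, which adds reversibly to the β-carbon of enone 4 (C1'-C2' bond) to give adduct 6, and the methyl ketone enolate of 6 then attacks one malonate ester in a Claisen condensation (C5'-C6' bond) with loss of methoxide. The closest known reaction type is the malonate-enone Michael-Claisen annulation that delivers 5-substituted carbomethoxy cyclohexane-1,3-diones (dihydroresorcylates). Ring C closes in the 6-exo-trig mode, the only alternative enolate (at the methoxy-bearing carbon) being able to reach the esters only through a four-membered ring. The three sp3 centres arise without control, which is intended because step 4 removes all of them. The step needs 1,4- over 1,2-addition and addition faster than γ-deprotonation of 4 with loss of benzyl alcohol: the soft, reversibly adding malonate secures the first, and formation of the strongly acidic 1,3-dione enolate, which drains every preceding equilibrium, is expected to secure the second although the α-methoxy group lowers the electrophilicity of the β-carbon.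

**Step 4**
Reactants: 7 methyl 6-[2-(benzyloxy)ethyl]-5-methoxy-2,4-dioxocyclohexane-1-carboxylate
Product: 9 methyl 2-[2-(benzyloxy)ethyl]-4,6-dihydroxy-3-methoxybenzoate, via bromodione 8 (not isolated)
Conditions: Br2 (1.0 equiv), DMF, 0 °C, dark; then 60 °C
Reagents that add atoms: none
Why: Halogenation–dehydrohalogenation aromatization of a 2,4-dioxocyclohexane-1-carboxylate, in which the dione enol is brominated between the carbonyls to 8, bromine transposition under the HBr formed and loss of HBr give a dienone that tautomerizes to the resorcylate, while loss of methanol should not compete because C2'-H is not acidic and C3' cannot ionize next to a carbonyl, and one equivalent of Br2 limits attack at C5' of the product.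

**Step 5**
Reactants: 9 methyl 2-[2-(benzyloxy)ethyl]-4,6-dihydroxy-3-methoxybenzoate
Product: 10 methyl 2-[2-(benzyloxy)ethyl]-3,4,6-trimethoxybenzoate
Conditions: MeI (3 equiv), K2CO3 (3 equiv), DMF, 40 °C
Reagents that add atoms: iodomethane, CI
Why: Williamson O-methylation of both phenols, the warm DMF being needed for the C6' hydroxyl that is hydrogen-bonded to the ester.

**Step 6**
Reactants: 10 methyl 2-[2-(benzyloxy)ethyl]-3,4,6-trimethoxybenzoate
Product: 11 methyl 2-(2-hydroxyethyl)-3,4,6-trimethoxybenzoate
Conditions: H2 (1 atm), 10% Pd/C, EtOAc, rt; crude product used at once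
Reagents that add atoms: none
Why: Hydrogenolysis of the benzyl ether leaves aryl methyl ethers and the ester untouched, and the neutral medium together with the doubly ortho-substituted, twisted ester should hold back lactonization to the isochromanone until the alcohol is oxidized.

**Step 7**
Reactants: 11 methyl 2-(2-hydroxyethyl)-3,4,6-trimethoxybenzoate
Product: 13 2-[2,3,5-trimethoxy-6-(methoxycarbonyl)phenyl]acetic acid, via arylacetaldehyde 12 (not isolated)
Conditions: TEMPO (0.2 equiv), PhI(OAc)2 (2.2 equiv), MeCN/H2O (1:1), rt
Reagents that add atoms: water, O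
Why: Oxoammonium-mediated oxidation of the primary alcohol to aldehyde 12 and, through its hydrate, to the acid, under conditions free of chlorinating species so that the electron-rich ring C is not attacked.

**Step 8**
Reactants: 13 2-[2,3,5-trimethoxy-6-(methoxycarbonyl)phenyl]acetic acid
Product: 14 methyl 3,4,6-trimethoxy-2-(2-methoxy-2-oxoethyl)benzoate
Conditions: MeI (1.5 equiv), K2CO3 (1.5 equiv), DMF, rt
Reagents that add atoms: iodomethane, CI
Why: SN2 alkylation of the carboxylate gives the aliphatic methyl ester that serves as the acyl donor in step 11.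

**Step 9**
Reactants: 15 5-heptylresorcinol
Product: 16 1-(2-heptyl-4,6-dihydroxyphenyl)ethan-1-one
Conditions: AcOH (1.1 equiv), BF3·OEt2 (solvent), 90 °C; aqueous NaOAc work-up
Reagents that add atoms: acetic acid, CC(=O)O
Why: Friedel–Crafts acylation of a 5-alkylresorcinol goes mainly to C4, ortho to one hydroxyl and para to the other, as in the acetylation of orcinol, and the minor isomer acylated between the hydroxyls is removed by chromatography.

**Step 10**
Reactants: 16 1-(2-heptyl-4,6-dihydroxyphenyl)ethan-1-one
Product: 17 1-(2-heptyl-6-hydroxy-4-methoxyphenyl)ethan-1-one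
Conditions: MeI (1.05 equiv), K2CO3 (1.1 equiv), acetone, rt
Reagents that add atoms: iodomethane, CI
Why: Selective Williamson methylation of the para hydroxyl, since the ortho hydroxyl is hydrogen-bonded to the ketone and much less nucleophilic.

**Step 11**
Reactants: 17 1-(2-heptyl-6-hydroxy-4-methoxyphenyl)ethan-1-one; 14 methyl 3,4,6-trimethoxy-2-(2-methoxy-2-oxoethyl)benzoate
Product: 19 methyl 2-[(5-heptyl-7-methoxy-4-oxo-4H-chromen-2-yl)methyl]-3,4,6-trimethoxybenzoate, via 1,3-diketone 18 (not isolated)
Conditions: 17 (1.3 equiv), NaH (4 equiv), THF, 0 °C to reflux, slow addition of 14; then conc. HCl, AcOH, 60 °C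
Reagents that add atoms: none
Why: Crossed Claisen condensation of the methyl ketone enolate with the unhindered aliphatic ester of 14 (the doubly ortho-substituted benzoate is inert), driven by deprotonation of diketone 18, followed by the classical acid cyclodehydration of an o-hydroxyaryl 1,3-diketone, in which the phenol adds to the distal carbonyl and water is lost to close ring B.

**Step 12**
Reactants: 19 methyl 2-[(5-heptyl-7-methoxy-4-oxo-4H-chromen-2-yl)methyl]-3,4,6-trimethoxybenzoate
Product: 20 3,4,6-trihydroxy-2-[(5-heptyl-7-hydroxy-4-oxo-4H-chromen-2-yl)methyl]benzoic acid (CNP0272037.0)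
Conditions: BBr3 (12 equiv), CH2Cl2, −78 °C to rt, then 40 °C; ice-water quench and work-up under argon
Reagents that add atoms: none
Why: BBr3 demethylation by bromide attack on the O-methyl groups of the boron-complexed aryl ethers, with the methyl ester, activated by boron chelation between the C6' oxygen and the ester carbonyl, losing its methyl in the same way, while the chromone and the heptyl chain are inert and the air-sensitive hydroxyquinol is protected by the inert work-up.

**Compound list**
1 | dimethyl (1-diazo-2-oxopropyl)phosphonate | CC(=O)C(=[N+]=[N-])P(=O)(OC)OC | starting material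
2 | dimethyl (1-methoxy-2-oxopropyl)phosphonate | CC(=O)C(OC)P(=O)(OC)OC | intermediate
3 | 3-(benzyloxy)propanal | O=CCCOCc1ccccc1 | starting material
4 | (Z)-6-(benzyloxy)-3-methoxyhex-3-en-2-one | CC(=O)/C(OC)=C/CCOCc1ccccc1 | intermediate
5 | dimethyl malonate | COC(=O)CC(=O)OC | starting material
6 | dimethyl 2-[1-(benzyloxy)-4-methoxy-5-oxohexan-3-yl]propanedioate | COC(=O)C(C(=O)OC)C(CCOCc1ccccc1)C(OC)C(C)=O | intermediate
7 | methyl 6-[2-(benzyloxy)ethyl]-5-methoxy-2,4-dioxocyclohexane-1-carboxylate | COC(=O)C1C(=O)CC(=O)C(OC)C1CCOCc1ccccc1 | intermediate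
8 | methyl 6-[2-(benzyloxy)ethyl]-3-bromo-5-methoxy-2,4-dioxocyclohexane-1-carboxylate | COC(=O)C1C(=O)C(Br)C(=O)C(OC)C1CCOCc1ccccc1 | intermediate
9 | methyl 2-[2-(benzyloxy)ethyl]-4,6-dihydroxy-3-methoxybenzoate | COC(=O)c1c(O)cc(O)c(OC)c1CCOCc1ccccc1 | intermediate
10 | methyl 2-[2-(benzyloxy)ethyl]-3,4,6-trimethoxybenzoate | COC(=O)c1c(OC)cc(OC)c(OC)c1CCOCc1ccccc1 | intermediate
11 | methyl 2-(2-hydroxyethyl)-3,4,6-trimethoxybenzoate | COC(=O)c1c(OC)cc(OC)c(OC)c1CCO | intermediate
12 | methyl 3,4,6-trimethoxy-2-(2-oxoethyl)benzoate | COC(=O)c1c(OC)cc(OC)c(OC)c1CC=O | intermediate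
13 | 2-[2,3,5-trimethoxy-6-(methoxycarbonyl)phenyl]acetic acid | COC(=O)c1c(OC)cc(OC)c(OC)c1CC(=O)O | intermediate
14 | methyl 3,4,6-trimethoxy-2-(2-methoxy-2-oxoethyl)benzoate | COC(=O)Cc1c(OC)c(OC)cc(OC)c1C(=O)OC | intermediate
15 | 5-heptylresorcinol | CCCCCCCc1cc(O)cc(O)c1 | starting material
16 | 1-(2-heptyl-4,6-dihydroxyphenyl)ethan-1-one | CCCCCCCc1cc(O)cc(O)c1C(C)=O | intermediate
17 | 1-(2-heptyl-6-hydroxy-4-methoxyphenyl)ethan-1-one | CCCCCCCc1cc(OC)cc(O)c1C(C)=O | intermediate
18 | methyl 2-[4-(2-heptyl-6-hydroxy-4-methoxyphenyl)-2,4-dioxobutyl]-3,4,6-trimethoxybenzoate | CCCCCCCc1cc(OC)cc(O)c1C(=O)CC(=O)Cc1c(OC)c(OC)cc(OC)c1C(=O)OC | intermediate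
19 | methyl 2-[(5-heptyl-7-methoxy-4-oxo-4H-chromen-2-yl)methyl]-3,4,6-trimethoxybenzoate | CCCCCCCc1cc(OC)cc2oc(Cc3c(OC)c(OC)cc(OC)c3C(=O)OC)cc(=O)c12 | intermediate
20 | 3,4,6-trihydroxy-2-[(5-heptyl-7-hydroxy-4-oxo-4H-chromen-2-yl)methyl]benzoic acid | CCCCCCCc1cc(O)cc2oc(Cc3c(O)c(O)cc(O)c3C(=O)O)cc(=O)c12 | target

**Step count**
Total: 12 steps. Longest linear sequence: 10 steps (steps 1 to 8, 11 and 12); steps 9 and 10 form the two-step branch to ketone 17.

**Steps most likely to fail**

Step 3. Conjugate addition to the β-carbon of the captodative enone may be too slow, so that γ-deprotonation with loss of benzyl alcohol or self-condensation of the methyl ketone wins. The fallback sets out from aldehyde 3 and malonate 5 and comes back at dione 7, forming the C2'–C3' bond with reversed polarity. Knoevenagel condensation of 3 with 5 (TiCl4, pyridine, THF, 0 °C) should give dimethyl 2-[3-(benzyloxy)propylidene]malonate F1, a far stronger acceptor. Commercial methoxyacetone is silylated under equilibrating conditions (Me3SiCl, Et3N, NaI, MeCN) to (Z)-1-methoxy-2-(trimethylsilyloxy)prop-1-ene F2. Mukaiyama–Michael addition of F2 to F1 (TiCl4, CH2Cl2, −78 °C) should give adduct 6, now isolated, and NaOMe in MeOH then closes the C5'–C6' bond to 7.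

Step 11. Proton transfer from the arylacetate to the ketone enolate may stall the acylation, the ester may self-condense, or the diketone enol may lactonize onto the ring C ester. The fallback sets out from ketone 17 and acid 13 and comes back at chromone 19, using soft enolization in place of a strong base. Ketone 17 is protected (MOMCl, iPr2NEt, CH2Cl2) as 1-[2-heptyl-4-methoxy-6-(methoxymethoxy)phenyl]ethan-1-one F3. Acid 13 is converted (1H-benzotriazole, SOCl2, CH2Cl2) into methyl 2-[2-(1H-benzotriazol-1-yl)-2-oxoethyl]-3,4,6-trimethoxybenzoate F4. C-Acylation of F3 with F4 (MgBr2·OEt2, iPr2NEt, CH2Cl2, rt) should give methyl 2-{4-[2-heptyl-4-methoxy-6-(methoxymethoxy)phenyl]-2,4-dioxobutyl}-3,4,6-trimethoxybenzoate F5. HCl in MeOH at 50 °C then removes the acetal and cyclodehydrates to 19.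

Step 4. Bromination of the already aromatized, very electron-rich product at C5' may consume the oxidant and leave a mixture of dione, resorcylate and bromoresorcylate. The fallback sets out from dione 7 and comes back at alcohol 11, using bromine as a deliberate, traceless blocking group. Br2 (2.1 equiv) with NaOAc in AcOH should aromatize and brominate in one operation to methyl 2-[2-(benzyloxy)ethyl]-5-bromo-4,6-dihydroxy-3-methoxybenzoate F6. Methylation (MeI, K2CO3, DMF) gives methyl 2-[2-(benzyloxy)ethyl]-5-bromo-3,4,6-trimethoxybenzoate F7. Hydrogenolysis (H2, 10% Pd/C, Et3N, EtOAc/MeOH) then removes the aryl bromide and the benzyl ether together to give 11.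

**Further compounds**
F1 | step 3 | dimethyl 2-[3-(benzyloxy)propylidene]malonate | COC(=O)C(=CCCOCc1ccccc1)C(=O)OC
F2 | step 3 | (Z)-1-methoxy-2-(trimethylsilyloxy)prop-1-ene | CO/C=C(/C)O[Si](C)(C)C
F3 | step 11 | 1-[2-heptyl-4-methoxy-6-(methoxymethoxy)phenyl]ethan-1-one | CCCCCCCc1cc(OC)cc(OCOC)c1C(C)=O
F4 | step 11 | methyl 2-[2-(1H-benzotriazol-1-yl)-2-oxoethyl]-3,4,6-trimethoxybenzoate | COC(=O)c1c(OC)cc(OC)c(OC)c1CC(=O)n1nnc2ccccc21
F5 | step 11 | methyl 2-{4-[2-heptyl-4-methoxy-6-(methoxymethoxy)phenyl]-2,4-dioxobutyl}-3,4,6-trimethoxybenzoate | CCCCCCCc1cc(OC)cc(OCOC)c1C(=O)CC(=O)Cc1c(OC)c(OC)cc(OC)c1C(=O)OC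
F6 | step 4 | methyl 2-[2-(benzyloxy)ethyl]-5-bromo-4,6-dihydroxy-3-methoxybenzoate | COC(=O)c1c(O)c(Br)c(O)c(OC)c1CCOCc1ccccc1
F7 | step 4 | methyl 2-[2-(benzyloxy)ethyl]-5-bromo-3,4,6-trimethoxybenzoate | COC(=O)c1c(OC)c(Br)c(OC)c(OC)c1CCOCc1ccccc1
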